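**Assumption:** the SMILES is read literally. It encodes H‑5 and the C‑10 methyl on the same face, i.e. a cis‑fused decalin (4R,5S,8R,9R,10S). Labdane locants are used throughout (C4 = CH3/CH2O carbon, C5/C10 = ring fusion, C8 = carbinol, C9 = side‑chain carbon; α = face opposite the C‑10 methyl).

## Retrosynthetic overview

1. Z‑Coumarate: propiolate ester of the C4 CH2OH, Sonogashira coupling with 4‑iodophenol, syn semihydrogenation. The diene comes from a terminal alkyne and ethene (enyne metathesis).
2. C8 carbinol: α‑epoxidation of the 8(17)‑methylidene compound, then hydride opening; the same hydride reduces the C4 ester.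
3. Key step: the C1–C10 bond is made by 6‑exo radical cyclisation of a primary alkyl radical onto the β‑carbon of a 3‑methylcyclohexenone. The tether forces the cis fusion; the enoxyl radical is captured by boron and C‑alkylated at C9 in the same flask.
4. C4–C5 bond and both stereocentres: Claisen rearrangement of the cyclic ketene acetal from α‑methyl‑δ‑valerolactone and (R)‑2‑methylcyclohex‑2‑enol (chirality from a CBS reduction).
5. Ring order: ring B is present from the start (2‑methylcyclohex‑2‑enone); ring A is closed second, in the radical step.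

## Route

Step 1
Reactants: 1 2-methylcyclohex-2-en-1-one
Product: 2 (1R)-2-methylcyclohex-2-en-1-ol
Conditions: (S)-2-methyl-CBS-oxazaborolidine (10 mol %), BH3·SMe2, THF, −20 °C; MeOH quench
Reagents that add atoms: none
Why: Corey–Bakshi–Shibata reduction, in which the 2‑methylalkenyl arm acts as the large group so that the (S)‑catalyst gives the (R)‑allylic alcohol, the only external source of chirality in the route.

Step 2
Reactants: 3 3-methyloxan-2-one (α-methyl-δ-valerolactone; racemic)
Product: 5 2,2-dimethoxy-3-methyloxane, via O-methyl lactonium tetrafluoroborate 4 (not isolated)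
Conditions: Me3OBF4, CH2Cl2, rt; then NaOMe, MeOH, −78 → 0 °C
Reagents that add atoms: trimethyloxonium tetrafluoroborate C[O+](C)C.F[B-](F)(F)F; sodium methoxide [Na+].[O-]C
Why: Meerwein O‑methylation of the lactone carbonyl followed by methoxide capture is the classical lactone orthoester synthesis, and the α‑stereocentre does not matter because it becomes sp2 in step 3.

Step 3
Reactants: 2 (1R)-2-methylcyclohex-2-en-1-ol; 5 2,2-dimethoxy-3-methyloxane
Product: 8 (3R)-3-methyl-3-[(1S)-2-methylcyclohex-2-en-1-yl]oxan-2-one, via mixed orthoester 6 (not isolated), via cyclic ketene acetal 7 (not isolated)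
Conditions: 5 (2 equiv), 2,4,6-trimethylbenzoic acid (5 mol %), xylenes, 140 °C, MeOH distilled off
Reagents that add atoms: none
Why: Johnson–Claisen rearrangement in which the ketene acetal geometry is locked by the oxane ring and the suprafacial [3,3] shift through the boat transition state preferred by cyclohex‑2‑enyl systems (only the methyl group sits under the carbocycle) transfers the carbinol chirality to C5 (S) and sets the quaternary C4 (R).

Step 4
Reactants: 8 (3R)-3-methyl-3-[(1S)-2-methylcyclohex-2-en-1-yl]oxan-2-one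
Product: 11 methyl (2R)-5-iodo-2-methyl-2-[(1S)-2-methylcyclohex-2-en-1-yl]pentanoate, via trimethylsilyl ester 9 (not isolated), via iodo acid 10 (not isolated)
Conditions: Me3SiI, 2,6-di-tert-butylpyridine (cat.), CH2Cl2, 0 °C → rt; MeOH; then Me3SiCHN2, PhMe/MeOH, 0 °C
Reagents that add atoms: iodotrimethylsilane C[Si](C)(C)I; (trimethylsilyl)diazomethane C[Si](C)(C)C=[N+]=[N-]
Why: Silyl‑activated SN2 opening of the lactone by iodide at the unhindered O–CH2 carbon, then methanolysis of the silyl ester and diazoalkane esterification, with no stereocentre touched.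

Step 5
Reactants: 11 methyl (2R)-5-iodo-2-methyl-2-[(1S)-2-methylcyclohex-2-en-1-yl]pentanoate
Product: 12 methyl (2R)-5-iodo-2-methyl-2-[(1S)-2-methyl-4-oxocyclohex-2-en-1-yl]pentanoate
Conditions: Rh2(caprolactamate)4 (1 mol %), t-BuOOH (70 % aq, 5 equiv), K2CO3 (0.5 equiv), CH2Cl2, rt
Reagents that add atoms: tert-butyl hydroperoxide CC(C)(C)OO
Why: Catalytic allylic C–H oxidation attacks the ring CH2 next to the alkene CH (as 1‑methylcyclohexene gives 3‑methylcyclohex‑2‑enone), while the allylic C5–H is shielded by the neighbouring quaternary carbon, and this creates the enone radical acceptor.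

Step 6
Reactants: 13 but-3-yn-1-ol
Product: 14 but-3-yn-1-yl trifluoromethanesulfonate
Conditions: Tf2O, pyridine, CH2Cl2, −78 → −20 °C; used at once
Reagents that add atoms: trifluoromethanesulfonic anhydride O=S(=O)(OS(=O)(=O)C(F)(F)F)C(F)(F)F
Why: Standard O‑triflation of a primary alcohol gives an alkylating agent reactive enough for a hindered enolate at low temperature.

Step 7
Reactants: 12 methyl (2R)-5-iodo-2-methyl-2-[(1S)-2-methyl-4-oxocyclohex-2-en-1-yl]pentanoate; 14 but-3-yn-1-yl trifluoromethanesulfonate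
Product: 17 methyl (1R,4aS,5R,8aS)-5-(but-3-yn-1-yl)-1,4a-dimethyl-6-oxodecahydronaphthalene-1-carboxylate, via diethylboron enolate 15 (not isolated), via lithium enoxyborate 16 (not isolated)
Conditions: Et3B (1.5 equiv), air (slow, syringe pump), PhH, 0.01 M, rt; evaporate under Ar; THF, MeLi (1.0 equiv), −78 °C; then 14 (2 equiv), −78 → −20 °C
Reagents that add atoms: none
Why: Proposed new method: Et• from Et3B/O2 abstracts iodine from 12, the primary C1 radical closes ring A by 6‑exo‑trig attack on the enone β‑carbon C10 from the face on which the tether hangs (quaternary C10, cis ring fusion), the enoxyl radical is captured by Et3B as a regiodefined boron enolate with release of Et• (chain), and MeLi converts this into a borate enolate that is C‑alkylated by 14 on the convex β face anti to the new C10–C1 bond (9R, also the more stable C9 epimer); the closest known reaction types are trialkylborane‑mediated radical conjugate addition of alkyl iodides to enones giving boron enolates and regiospecific C‑alkylation of enoxyborates.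

Step 8
Reactants: 17 methyl (1R,4aS,5R,8aS)-5-(but-3-yn-1-yl)-1,4a-dimethyl-6-oxodecahydronaphthalene-1-carboxylate
Product: 18 methyl (1R,4aR,5S,8aS)-5-(but-3-yn-1-yl)-1,4a-dimethyl-6-methylidenedecahydronaphthalene-1-carboxylate (same spatial arrangement as 17; descriptors change by priority only)
Conditions: Ph3PCH3Br (4 equiv), KOtBu (3.8 equiv), PhMe, 90 °C
Reagents that add atoms: methyltriphenylphosphonium bromide C[P+](c1ccccc1)(c1ccccc1)c1ccccc1.[Br-]
Why: Wittig methylenation of the hindered ketone in hot toluene, where the base‑labile C9 centre is safe because the configuration from step 7 (side chain equatorial in the chair with the C10 methyl axial) is the thermodynamic one.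

Step 9
Reactants: 18 methyl (1R,4aR,5S,8aS)-5-(but-3-yn-1-yl)-1,4a-dimethyl-6-methylidenedecahydronaphthalene-1-carboxylate
Product: 19 8α,17-epoxide of 18 (spiro-oxirane at C8 with oxygen on the face opposite the C10 methyl and CH2 on the same face; other centres as in 17)
Conditions: dimethyldioxirane, acetone, −20 → 0 °C
Reagents that add atoms: dimethyldioxirane CC1(C)OO1
Why: Epoxidation of the exocyclic 1,1‑disubstituted alkene from the α face, anti to the axial angular methyl that shields the β face 1,3 to C8 (the control seen for labd‑8(17)‑enes), places the oxygen α at C8 while the alkyne is inert.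

Step 10
Reactants: 19 8α,17-epoxide of 18
Product: 20 (1R,2R,4aS,5R,8aS)-1-(but-3-yn-1-yl)-5-(hydroxymethyl)-2,5,8a-trimethyldecahydronaphthalen-2-ol
Conditions: LiAlH4, THF, 0 °C → reflux; Fieser work-up
Reagents that add atoms: none
Why: Hydride opens the spiro‑epoxide by SN2 attack at its CH2 terminus, so the C8–O bond and the 8α‑OH/8β‑CH3 centre stay intact, and the same reagent reduces the methyl ester to the neopentyl primary alcohol.

Step 11
Reactants: 20 (1R,2R,4aS,5R,8aS)-1-(but-3-yn-1-yl)-5-(hydroxymethyl)-2,5,8a-trimethyldecahydronaphthalen-2-ol; 21 ethene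
Product: 22 (1R,2R,4aS,5R,8aS)-5-(hydroxymethyl)-2,5,8a-trimethyl-1-(3-methylidenepent-4-en-1-yl)decahydronaphthalen-2-ol
Conditions: second-generation Grubbs catalyst (5 mol %), ethene (1 atm), PhMe, 60 °C
Reagents that add atoms: none
Why: Ethene–alkyne cross enyne metathesis converts the terminal alkyne into the 2‑substituted buta‑1,3‑diene, with no other alkene present and free hydroxyls tolerated.

Step 12
Reactants: 22 (1R,2R,4aS,5R,8aS)-5-(hydroxymethyl)-2,5,8a-trimethyl-1-(3-methylidenepent-4-en-1-yl)decahydronaphthalen-2-ol; 23 prop-2-ynoic acid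
Product: 24 [(1R,4aS,5R,6R,8aS)-6-hydroxy-1,4a,6-trimethyl-5-(3-methylidenepent-4-en-1-yl)decahydronaphthalen-1-yl]methyl prop-2-ynoate
Conditions: DCC, DMAP (5 mol %), CH2Cl2, −20 → 0 °C
Reagents that add atoms: none
Why: Steglich esterification acylates the primary neopentyl hydroxyl selectively over the tertiary C8 hydroxyl.

Step 13
Reactants: 24 [(1R,4aS,5R,6R,8aS)-6-hydroxy-1,4a,6-trimethyl-5-(3-methylidenepent-4-en-1-yl)decahydronaphthalen-1-yl]methyl prop-2-ynoate; 25 4-iodophenol
Product: 26 [(1R,4aS,5R,6R,8aS)-6-hydroxy-1,4a,6-trimethyl-5-(3-methylidenepent-4-en-1-yl)decahydronaphthalen-1-yl]methyl 3-(4-hydroxyphenyl)prop-2-ynoate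
Conditions: Pd(PPh3)2Cl2 (3 mol %), CuI (5 mol %), K2CO3, THF, rt → 40 °C
Reagents that add atoms: none
Why: Sonogashira coupling of the terminal ynoate with the aryl iodide, using carbonate instead of an amine to avoid conjugate addition, tolerates the free phenol, the tertiary alcohol and the diene.

Step 14
Reactants: 26 [(1R,4aS,5R,6R,8aS)-6-hydroxy-1,4a,6-trimethyl-5-(3-methylidenepent-4-en-1-yl)decahydronaphthalen-1-yl]methyl 3-(4-hydroxyphenyl)prop-2-ynoate
Product: 27 [(1R,4aS,5R,6R,8aS)-6-hydroxy-1,4a,6-trimethyl-5-(3-methylidenepent-4-en-1-yl)decahydronaphthalen-1-yl]methyl (2Z)-3-(4-hydroxyphenyl)prop-2-enoate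
Conditions: H2 (1 atm), Pd/CaCO3 poisoned with Pb(OAc)2, quinoline, EtOAc, 0 °C; stopped at 1.0 equiv H2
Reagents that add atoms: none
Why: Lindlar semihydrogenation adds H2 syn to the conjugated alkyne to give the (Z)‑cinnamate, the alkyne binding far more strongly than the diene.

## Compound list

1 | 2-methylcyclohex-2-en-1-one | CC1=CCCCC1=O | starting material
2 | (1R)-2-methylcyclohex-2-en-1-ol | O[C@@H]1CCCC=C1C | intermediate
3 | 3-methyloxan-2-one (racemic) | CC1CCCOC1=O | starting material
4 | 6-methoxy-5-methyl-3,4-dihydro-2H-pyran-1-ium tetrafluoroborate (not isolated) | COC1=[O+]CCCC1C.F[B-](F)(F)F | intermediate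
5 | 2,2-dimethoxy-3-methyloxane (racemic) | COC1(OC)OCCCC1C | intermediate
6 | 2-methoxy-3-methyl-2-{[(1R)-2-methylcyclohex-2-en-1-yl]oxy}oxane (mixed orthoester, not isolated) | CC1CCCOC1(OC)O[C@@H]2CCCC=C2C | intermediate
7 | 5-methyl-6-{[(1R)-2-methylcyclohex-2-en-1-yl]oxy}-3,4-dihydro-2H-pyran (ketene acetal, not isolated) | CC1=C(O[C@@H]2CCCC=C2C)OCCC1 | intermediate
8 | (3R)-3-methyl-3-[(1S)-2-methylcyclohex-2-en-1-yl]oxan-2-one | C[C@@]1(CCCOC1=O)[C@H]2CCCC=C2C | intermediate
9 | trimethylsilyl (2R)-5-iodo-2-methyl-2-[(1S)-2-methylcyclohex-2-en-1-yl]pentanoate (not isolated) | C[Si](C)(C)OC(=O)[C@](C)(CCCI)[C@H]1CCCC=C1C | intermediate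
10 | (2R)-5-iodo-2-methyl-2-[(1S)-2-methylcyclohex-2-en-1-yl]pentanoic acid (not isolated) | OC(=O)[C@](C)(CCCI)[C@H]1CCCC=C1C | intermediate
11 | methyl (2R)-5-iodo-2-methyl-2-[(1S)-2-methylcyclohex-2-en-1-yl]pentanoate | COC(=O)[C@](C)(CCCI)[C@H]1CCCC=C1C | intermediate
12 | methyl (2R)-5-iodo-2-methyl-2-[(1S)-2-methyl-4-oxocyclohex-2-en-1-yl]pentanoate | COC(=O)[C@](C)(CCCI)[C@H]1CCC(=O)C=C1C | intermediate
13 | but-3-yn-1-ol | C#CCCO | starting material
14 | but-3-yn-1-yl trifluoromethanesulfonate | C#CCCOS(=O)(=O)C(F)(F)F | intermediate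
15 | methyl (1R,4aS,8aS)-6-[(diethylboranyl)oxy]-1,4a-dimethyl-1,2,3,4,4a,7,8,8a-octahydronaphthalene-1-carboxylate (not isolated) | CCB(CC)OC1=C[C@@]2(C)CCC[C@@](C)(C(=O)OC)[C@H]2CC1 | intermediate
16 | lithium diethyl(methyl)borate of enolate 15 (not isolated) | [Li+].CC[B-](C)(CC)OC1=C[C@@]2(C)CCC[C@@](C)(C(=O)OC)[C@H]2CC1 | intermediate
17 | methyl (1R,4aS,5R,8aS)-5-(but-3-yn-1-yl)-1,4a-dimethyl-6-oxodecahydronaphthalene-1-carboxylate | C#CCC[C@@H]1[C@@]2(C)CCC[C@@](C)(C(=O)OC)[C@H]2CCC1=O | intermediate
18 | methyl (1R,4aR,5S,8aS)-5-(but-3-yn-1-yl)-1,4a-dimethyl-6-methylidenedecahydronaphthalene-1-carboxylate | C#CCC[C@@H]1[C@@]2(C)CCC[C@@](C)(C(=O)OC)[C@H]2CCC1=C | intermediate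
19 | 8α,17-epoxide of 18 (spiro-oxirane, O anti to the C10 methyl) | C#CCC[C@@H]1[C@@]2(C)CCC[C@@](C)(C(=O)OC)[C@H]2CC[C@]13CO3 | intermediate
20 | (1R,2R,4aS,5R,8aS)-1-(but-3-yn-1-yl)-5-(hydroxymethyl)-2,5,8a-trimethyldecahydronaphthalen-2-ol | C#CCC[C@@H]1[C@@]2(C)CCC[C@@](C)(CO)[C@H]2CC[C@@]1(C)O | intermediate
21 | ethene | C=C | starting material
22 | (1R,2R,4aS,5R,8aS)-5-(hydroxymethyl)-2,5,8a-trimethyl-1-(3-methylidenepent-4-en-1-yl)decahydronaphthalen-2-ol | C=CC(=C)CC[C@@H]1[C@@]2(C)CCC[C@@](C)(CO)[C@H]2CC[C@@]1(C)O | intermediate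
23 | prop-2-ynoic acid | C#CC(=O)O | starting material
24 | [(1R,4aS,5R,6R,8aS)-6-hydroxy-1,4a,6-trimethyl-5-(3-methylidenepent-4-en-1-yl)decahydronaphthalen-1-yl]methyl prop-2-ynoate | C=CC(=C)CC[C@@H]1[C@@]2(C)CCC[C@@](C)(COC(=O)C#C)[C@H]2CC[C@@]1(C)O | intermediate
25 | 4-iodophenol | Oc1ccc(I)cc1 | starting material
26 | [(1R,4aS,5R,6R,8aS)-6-hydroxy-1,4a,6-trimethyl-5-(3-methylidenepent-4-en-1-yl)decahydronaphthalen-1-yl]methyl 3-(4-hydroxyphenyl)prop-2-ynoate | C=CC(=C)CC[C@@H]1[C@@]2(C)CCC[C@@](C)(COC(=O)C#Cc3ccc(O)cc3)[C@H]2CC[C@@]1(C)O | intermediate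
27 | [(1R,4aS,5R,6R,8aS)-6-hydroxy-1,4a,6-trimethyl-5-(3-methylidenepent-4-en-1-yl)decahydronaphthalen-1-yl]methyl (2Z)-3-(4-hydroxyphenyl)prop-2-enoate | C=CC(=C)CC[C@@H]1[C@@]2(C)CCC[C@@](C)(COC(=O)/C=C\c3ccc(O)cc3)[C@H]2CC[C@@]1(C)O | target

## Step count and risks

Total steps: 14. Longest linear sequence: 12 (steps 1, 3–5, 7–14).

**Step 7 (one‑pot radical cyclisation and borate alkylation).** The chain may be short for a primary iodide, and the hindered enolate may react slowly or on oxygen. The fallback sets out from iodo‑enone 12 and separates the two events. A nickel‑catalysed reductive radical conjugate cyclisation (NiCl2(dme), neocuproine, Mn powder, Et3SiCl, DMF, rt) gives the isolable triethylsilyl enol ether methyl (1R,4aS,8aS)-1,4a-dimethyl-6-(triethylsilyloxy)-1,2,3,4,4a,7,8,8a-octahydronaphthalene-1-carboxylate F1. Mukaiyama–Michael addition of this enol ether to acrolein (TiCl4, CH2Cl2, −78 °C) forms the C9–C11 bond from the same convex face and gives the keto aldehyde methyl (1R,4aS,5R,8aS)-1,4a-dimethyl-6-oxo-5-(3-oxopropyl)decahydronaphthalene-1-carboxylate F2. Homologation with the Ohira–Bestmann reagent (K2CO3, MeOH) turns the aldehyde into the terminal alkyne, and the sequence comes back to the route at ketone 17.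

**Step 9 (facial selectivity at C8).** The α‑selectivity rests on the chair with the C10 methyl axial being the reacting conformer. If the other chair reacts, the oxidant enters from the β face. The fallback sets out from ketone 17 and uses the opposite polarity, which gives the opposite outcome for the same facial preference. MeLi/CeCl3 (THF, −78 °C) adds the methyl group to the C8 carbonyl and gives the tertiary alcohol methyl (1R,4aS,5R,6R,8aS)-5-(but-3-yn-1-yl)-6-hydroxy-1,4a,6-trimethyldecahydronaphthalene-1-carboxylate F3. LiAlH4 then reduces the ester, and the sequence comes back to the route at diol 20.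

**Step 14 (semihydrogenation beside the diene).** Over‑reduction of the terminal diene is the danger. The fallback sets out from diene diol 22 and makes the Z‑alkene on a fragment that carries no diene. Sonogashira coupling of 4‑iodophenol 25 with prop‑2‑ynoic acid 23 (Pd(PPh3)4, DBU, DMSO, rt) gives 3-(4-hydroxyphenyl)prop-2-ynoic acid F4. Lindlar semihydrogenation of that acid gives (2Z)-3-(4-hydroxyphenyl)prop-2-enoic acid F5. Carbodiimide esterification of 22 with this acid (DCC, DMAP cat., CH2Cl2, −20 °C, slow addition of the acid) comes back to the route at target 27.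

## Further compounds

F1 | step 7 | methyl (1R,4aS,8aS)-1,4a-dimethyl-6-(triethylsilyloxy)-1,2,3,4,4a,7,8,8a-octahydronaphthalene-1-carboxylate | CC[Si](CC)(CC)OC1=C[C@@]2(C)CCC[C@@](C)(C(=O)OC)[C@H]2CC1
F2 | step 7 | methyl (1R,4aS,5R,8aS)-1,4a-dimethyl-6-oxo-5-(3-oxopropyl)decahydronaphthalene-1-carboxylate | O=CCC[C@@H]1[C@@]2(C)CCC[C@@](C)(C(=O)OC)[C@H]2CCC1=O
F3 | step 9 | methyl (1R,4aS,5R,6R,8aS)-5-(but-3-yn-1-yl)-6-hydroxy-1,4a,6-trimethyldecahydronaphthalene-1-carboxylate | C#CCC[C@@H]1[C@@]2(C)CCC[C@@](C)(C(=O)OC)[C@H]2CC[C@@]1(C)O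
F4 | step 14 | 3-(4-hydroxyphenyl)prop-2-ynoic acid | OC(=O)C#Cc1ccc(O)cc1
F5 | step 14 | (2Z)-3-(4-hydroxyphenyl)prop-2-enoic acid | OC(=O)/C=C\c1ccc(O)cc1
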